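**Plan**
- Retrosynthesis: the C5 hydroxyl is first masked as its methyl ether; ring C is then cut at two bonds, C4–C3 and O1–C2.
- Enabling feature: C4 (the ring C carbonyl) is the formyl carbon of a ring A salicylaldehyde whose phenol oxygen becomes O1, and the C2(aryl)=C3(OMe) unit is an aryl methoxy alkyne carrying ring B.
- Forward: the ring A aldehyde comes from 1,2,3,5-tetramethoxybenzene by formylation and chelation-controlled mono-demethylation; the ynol ether comes from trichloroethylene, methoxide and 2-iodoanisole.
- A rhodium-catalysed oxidative annulation joins the two pieces and closes ring C in one operation; BCl3 then frees the peri C5 hydroxyl.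
- Stereochemistry: the target has no stereocentre; all selectivity questions are regiochemical (which ortho methoxyl is cleaved, orientation of alkyne insertion, which methoxyl falls last).

Key step: step 5

Assumption: the rhodacycles of step 5 are transient, catalyst-bound species; they are described in words there and carry no compound number.

Step 1
Reactants: 1 1,2,3,5-tetramethoxybenzene
Product: 3 2,3,4,6-tetramethoxybenzaldehyde, via aryl iminium salt 2 (not isolated)
Conditions: POCl3 (1.5 equiv), DMF, 0 °C → 70 °C; then H2O, 50 °C
Reagents that add atoms: N,N-dimethylformamide, CN(C)C=O; water, O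
Why: Vilsmeier–Haack formylation, in which the chloroiminium ion attacks one of the two equivalent free positions of the very electron-rich arene (each ortho and para to methoxyls) and hydrolysis of iminium salt 2 releases the aldehyde.

Step 2
Reactants: 3 2,3,4,6-tetramethoxybenzaldehyde
Product: 5 2-hydroxy-3,4,6-trimethoxybenzaldehyde, via aryloxydichloroborane chelate 4 (not isolated)
Conditions: BCl3 (1.1 equiv, 1 M in CH2Cl2), CH2Cl2, −78 °C → 0 °C; then H2O
Reagents that add atoms: none
Why: Chelation-controlled Lewis acid ether cleavage, in which BCl3 bound to the formyl oxygen should remove the methyl of the C2 methoxyl, the ortho methoxyl that the C3 methoxyl forces out of the ring plane and that is therefore the more basic and more strained, to give the six-membered chelate 4 that water hydrolyses.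

Step 3
Reactants: 6 trichloroethylene
Product: 7 (E)-1,2-dichloro-1-methoxyethene
Conditions: KH, MeOH (1 equiv), THF, 0 °C; then trichloroethylene, −50 °C → rt; distillation
Reagents that add atoms: methanol, CO
Why: Base-mediated elimination–addition of potassium methoxide on trichloroethylene (net vinylic substitution of one geminal chlorine with anti addition of methanol) is the standard entry to 1,2-dichlorovinyl ethers, the precursors of alkoxyacetylides.

Step 4
Reactants: 7 (E)-1,2-dichloro-1-methoxyethene; 8 2-iodoanisole
Product: 11 1-methoxy-2-(methoxyethynyl)benzene, via lithium methoxyacetylide 9 (not isolated), via (methoxyethynyl)zinc chloride 10 (not isolated)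
Conditions: n-BuLi (2.0 equiv), THF, −78 → −40 °C; ZnCl2 (1.1 equiv), −40 → 0 °C; 8 (0.8 equiv), Pd(PPh3)4 (3 mol %), 0 °C → rt; filtration through Et3N-washed basic alumina
Reagents that add atoms: none
Why: Deprotonation with loss of LiCl followed by chlorine–lithium exchange turns the dichlorovinyl ether into acetylide 9, transmetalation gives zinc acetylide 10, and a Negishi coupling under zerovalent palladium joins it to the aryl iodide under the non-acidic conditions an ynol ether requires.

Step 5
Reactants: 5 2-hydroxy-3,4,6-trimethoxybenzaldehyde; 11 1-methoxy-2-(methoxyethynyl)benzene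
Product: 12 3,5,7,8-tetramethoxy-2-(2-methoxyphenyl)-4H-chromen-4-one
Conditions: [Cp*RhCl2]2 (2.5 mol %), Cu(OAc)2 (2.2 equiv), K2CO3 (2.2 equiv), 4 Å MS, 1,4-dioxane, 70 °C, N2; 11 (2 equiv) added over 4 h
Reagents that add atoms: none
Why: Proposed new method: the phenoxide of 5 binds Cp*-ligated trivalent rhodium, acetate-assisted cleavage of the formyl C–H bond gives a five-membered acyl rhodacycle, syn insertion of the alkyne of 11 into the Rh–acyl bond forms C4–C3 within a seven-membered oxa-rhodacycle, and C–O reductive elimination forms O1–C2 before Cu(OAc)2 returns monovalent rhodium to the trivalent state. The closest known reaction type is the rhodium-catalysed oxidative coupling of salicylaldehydes with diaryl or aryl alkyl alkynes to 2,3-disubstituted chromones, which has not been run with an alkoxyalkyne as the two-carbon partner. Ring C closes by that C–O reductive elimination from the seven-membered metallacycle, a formal [4+2] union of the O1–C8a–C4a–C4 unit with the two alkyne carbons, and no stereocentre is created. The step needs the acyl group to migrate to the methoxy-bearing alkyne carbon, which is the electrophilic end of the polarised ynol ether, while the aryl-bearing carbon is the one such insertions normally place on rhodium and its 2-methoxy group can assist by coordination, so electronic and aryl effects act in the same direction. The ynol ether must also survive, which is why K2CO3 takes up the acetic acid released, sieves exclude water and 11 is added slowly in excess. Loss of CO from the acyl rhodium, which would lead to a benzofuran, should be held back by the moderate temperature and by fast insertion of the electron-rich alkyne.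

Step 6
Reactants: 12 3,5,7,8-tetramethoxy-2-(2-methoxyphenyl)-4H-chromen-4-one
Product: 14 5-hydroxy-3,7,8-trimethoxy-2-(2-methoxyphenyl)-4H-chromen-4-one (5-hydroxy-3,7,8,2'-tetramethoxyflavone), via C5 aryloxydichloroborane 13 (not isolated)
Conditions: BCl3 (2 equiv, 1 M in CH2Cl2), CH2Cl2, −78 °C → 0 °C; then aq HCl, MeOH
Reagents that add atoms: none
Why: Chelation-controlled demethylation, in which BCl3 bound to the C4 carbonyl forms a six-membered chelate only with the peri C5 oxygen, so this methyl is lost at low temperature while the C3 methoxyl (five-membered chelate) and the C7, C8 and C2' methoxyls should remain.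

**Compound list**
1 | 1,2,3,5-tetramethoxybenzene | COc1cc(OC)c(OC)c(OC)c1 | starting material
2 | dimethyl(2,3,4,6-tetramethoxybenzylidene)iminium dichlorophosphate | COc1cc(OC)c(C=[N+](C)C)c(OC)c1OC.[O-]P(=O)(Cl)Cl | intermediate
3 | 2,3,4,6-tetramethoxybenzaldehyde | COc1cc(OC)c(C=O)c(OC)c1OC | intermediate
4 | dichloro(2-formyl-3,5,6-trimethoxyphenoxy)borane | COc1cc(OC)c(C=O)c(OB(Cl)Cl)c1OC | intermediate
5 | 2-hydroxy-3,4,6-trimethoxybenzaldehyde | COc1cc(OC)c(C=O)c(O)c1OC | intermediate
6 | trichloroethylene | ClC=C(Cl)Cl | starting material
7 | (E)-1,2-dichloro-1-methoxyethene | CO/C(Cl)=C\Cl | intermediate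
8 | 2-iodoanisole | COc1ccccc1I | starting material
9 | lithium methoxyacetylide | [Li]C#COC | intermediate
10 | (methoxyethynyl)zinc chloride | COC#C[Zn]Cl | intermediate
11 | 1-methoxy-2-(methoxyethynyl)benzene | COC#Cc1ccccc1OC | intermediate
12 | 3,5,7,8-tetramethoxy-2-(2-methoxyphenyl)-4H-chromen-4-one | COc1ccccc1-c1oc2c(OC)c(OC)cc(OC)c2c(=O)c1OC | intermediate
13 | dichloro{[3,7,8-trimethoxy-2-(2-methoxyphenyl)-4-oxo-4H-chromen-5-yl]oxy}borane | COc1ccccc1-c1oc2c(OC)c(OC)cc(OB(Cl)Cl)c2c(=O)c1OC | intermediate
14 | 5-hydroxy-3,7,8-trimethoxy-2-(2-methoxyphenyl)-4H-chromen-4-one | COc1ccccc1-c1oc2c(OC)c(OC)cc(O)c2c(=O)c1OC | target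

**Step count**
Total steps: 6. Longest linear sequence: 4 steps (steps 1, 2, 5, 6 from compound 1, or steps 3, 4, 5, 6 from compound 6).

**Steps most likely to fail**

Step 5. The ynol ether may be consumed by addition of acetate, phenol or water before it inserts, insertion may take the opposite orientation, or the acyl rhodium may lose CO. The fallback uses only known chemistry, sets out from 1 and comes back to the route at 12. Friedel–Crafts acylation of 1 with methoxyacetyl chloride and AlCl3 in Et2O/CH2Cl2, with concomitant loss of the crowded ortho methyl, would give 1-(2-hydroxy-3,4,6-trimethoxyphenyl)-2-methoxyethan-1-one F1. Acylation of its phenol with 2-methoxybenzoyl chloride in pyridine would give 2-(methoxyacetyl)-3,5,6-trimethoxyphenyl 2-methoxybenzoate F2. A Baker–Venkataraman acyl shift with KOH in pyridine would give 1-(2-hydroxy-3,4,6-trimethoxyphenyl)-2-methoxy-3-(2-methoxyphenyl)propane-1,3-dione F3. Cyclodehydration in AcOH with H2SO4 would close ring C to 12, and step 6 follows unchanged.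

Step 4. The metallated methoxyacetylene may decompose before it couples, and the electron-rich alkyne may hydrate or polymerise during isolation. The fallback makes the triple bond by elimination instead of cross-coupling; it sets out from 8 and comes back at 11. Iodine–magnesium exchange on 8 with iPrMgCl·LiCl and acylation with 2-methoxy-N-methoxy-N-methylacetamide would give 2-methoxy-1-(2-methoxyphenyl)ethan-1-one F4. Enolisation with LiN(SiMe3)2 and trapping with PhNTf2 would give (Z)-2-methoxy-1-(2-methoxyphenyl)ethenyl trifluoromethanesulfonate F5. KOtBu in THF at −78 °C would then effect anti elimination of triflate to 11, which would be taken into step 5 without storage.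

Step 2. Cleavage may compete at the less crowded C6 methoxyl, or a second methyl may be lost. The fallback moves the regiochemical decision from a chelation-controlled cleavage to a sterically controlled alkylation; it sets out from 3 and comes back at 5. Excess BCl3 at room temperature (or AlCl3 in CH2Cl2) would remove both ortho methyls to give 2,6-dihydroxy-3,4-dimethoxybenzaldehyde F6. One equivalent of MeI with K2CO3 in acetone should then methylate the less hindered hydroxyl, the one next to C5–H, and so return 5.

**Further compounds**
F1 | step 5 | 1-(2-hydroxy-3,4,6-trimethoxyphenyl)-2-methoxyethan-1-one | COCC(=O)c1c(O)c(OC)c(OC)cc1OC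
F2 | step 5 | 2-(methoxyacetyl)-3,5,6-trimethoxyphenyl 2-methoxybenzoate | COCC(=O)c1c(OC(=O)c2ccccc2OC)c(OC)c(OC)cc1OC
F3 | step 5 | 1-(2-hydroxy-3,4,6-trimethoxyphenyl)-2-methoxy-3-(2-methoxyphenyl)propane-1,3-dione (racemic, enolisable) | COC(C(=O)c1ccccc1OC)C(=O)c1c(O)c(OC)c(OC)cc1OC
F4 | step 4 | 2-methoxy-1-(2-methoxyphenyl)ethan-1-one | COCC(=O)c1ccccc1OC
F5 | step 4 | (Z)-2-methoxy-1-(2-methoxyphenyl)ethenyl trifluoromethanesulfonate | CO/C=C(\OS(=O)(=O)C(F)(F)F)c1ccccc1OC
F6 | step 2 | 2,6-dihydroxy-3,4-dimethoxybenzaldehyde | COc1cc(O)c(C=O)c(O)c1OC
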